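**Retrosynthetic overview**
- Target ⇐ primary-selective benzoylation at O7 of the 7,2-diol ⇐ mild hydrolysis of an acetonide tying O7 to O2 (locants: C1 quaternary epoxide carbon, C2–OH, C3–OBz, C4=C5, C6 epoxide CH, C7 exocyclic CH2).
- Key disconnection, C1–C6 and C6–O together: a Z-allylic sulfonium ylide (C6) adds to the C1 ketone of a 4-substituted 2,2-dimethyl-1,3-dioxan-5-one and the resulting alkoxide expels the sulfide.
- C3 benzoate ⇐ Mitsunobu inversion of an anti-aldol carbinol; Z-alkene ⇐ Lindlar reduction of an alkyne.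
- C2–C3 bond ⇐ L-proline aldol of 2,2-dimethyl-1,3-dioxan-5-one with 4-chlorobut-2-ynal.
- Ring order: the dioxane is a bought-in temporary template; cyclohexene and oxirane both form in the single ylide step (carbocycle first, oxirane immediately after); the dioxane is removed last.

Assumption: the stereo-SMILES is taken literally as the (1R,2S,3R,6S) enantiomer, and 4-chlorobut-2-yn-1-ol and 2,2-dimethyl-1,3-dioxan-5-one are treated as catalogue starting materials.

**Step 1**
Reactants: 1 4-chlorobut-2-yn-1-ol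
Product: 2 4-chlorobut-2-ynal
Conditions: MnO2 (activated, 10 equiv), CH2Cl2, rt; filter, use the solution directly
Reagents that add atoms: none
Why: oxidation of a propargylic alcohol with activated MnO2 stops cleanly at the ynal, and no stereocentre is involved.

**Step 2**
Reactants: 2 4-chlorobut-2-ynal; 3 2,2-dimethyl-1,3-dioxan-5-one
Product: 4 (4S)-4-[(1S)-4-chloro-1-hydroxybut-2-yn-1-yl]-2,2-dimethyl-1,3-dioxan-5-one
Conditions: L-proline (30 mol %), DMF, 4 °C, 4 d
Reagents that add atoms: none
Why: enamine (List–Houk type) aldol reaction in which the E-enamine of the cyclic ketone with L-proline attacks the Re face of the non-enolisable ynal in the acid-organised chair transition state, giving the anti adduct with (4S) at the future C2 and (1S) at the future C3, as established for this dioxanone with other aldehydes.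

**Step 3**
Reactants: 4 (4S)-4-[(1S)-4-chloro-1-hydroxybut-2-yn-1-yl]-2,2-dimethyl-1,3-dioxan-5-one
Product: 5 (1R)-4-chloro-1-[(4S)-2,2-dimethyl-5-oxo-1,3-dioxan-4-yl]but-2-yn-1-yl benzoate
Conditions: BzOH (1.5 equiv), PPh3 (1.5 equiv), DIAD (1.5 equiv), toluene, −20 to 0 °C
Reagents that add atoms: benzoic acid, OC(=O)c1ccccc1
Why: Mitsunobu esterification in which the propargylic carbinol is activated as its oxyphosphonium ion and displaced by benzoate with SN2 inversion, turning the anti (1S) alcohol into the (1R) benzoate with the C2/C3 relationship of the target while the ring stereocentre is untouched.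

**Step 4**
Reactants: 5 (1R)-4-chloro-1-[(4S)-2,2-dimethyl-5-oxo-1,3-dioxan-4-yl]but-2-yn-1-yl benzoate
Product: 6 (1R,2Z)-4-chloro-1-[(4S)-2,2-dimethyl-5-oxo-1,3-dioxan-4-yl]but-2-en-1-yl benzoate
Conditions: H2 (1 atm, stop at 1 equiv), Pd on CaCO3 poisoned with Pb(OAc)2 (Lindlar catalyst), quinoline, EtOAc, rt
Reagents that add atoms: none
Why: Lindlar semihydrogenation delivers H2 syn on the poisoned Pd surface to give only the Z-alkene that later lets C6 reach C1, and ketone, benzoate, acetonide and allylic chloride are not reduced at one equivalent of H2.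

**Step 5**
Reactants: 6 (1R,2Z)-4-chloro-1-[(4S)-2,2-dimethyl-5-oxo-1,3-dioxan-4-yl]but-2-en-1-yl benzoate
Product: 10 (1S,3S,6R,7S)-9,9-dimethyl-2,8,10-trioxatricyclo[5.4.0.0^{1,3}]undec-4-en-6-yl benzoate, via thiolanium salt 7 (not isolated), via sulfonium ylide 8 (not isolated), via alkoxide betaine 9 (not isolated)
Conditions: tetrahydrothiophene (3 equiv), AgBF4 (1.0 equiv), CH2Cl2, 0 °C to rt, dark; filter; then KN(SiMe3)2 (1.0 equiv), THF, −78 to −30 °C
Reagents that add atoms: none
Why: Proposed new method: S-alkylation of tetrahydrothiophene by the silver-activated allylic chloride gives salt 7, whose most acidic C–H (allylic, next to S+) is removed to give ylide 8; its α-carbon adds 6-exo to the very electrophilic, doubly α-oxygenated dioxanone carbonyl from the axial direction (intrinsic axial preference of 1,3-dioxan-5-ones, side chain held equatorial by the gem-dimethyl acetal, same sense as the cis-fused ketol of Robinson annulations), which forms the cyclohexene and fixes C1 with CH2O cis to C2–O; only the betaine 9 with O− and S+ anti can close by 3-exo-tet SN2 displacement of tetrahydrothiophene (the syn betaine reverts), which forms the oxirane and fixes C6; the closest known reaction types are the Corey–Chaykovsky epoxidation of ketones with allylic sulfonium ylides and intramolecular ylide epoxy-annulations of keto sulfonium salts.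

**Step 6**
Reactants: 10 (1S,3S,6R,7S)-9,9-dimethyl-2,8,10-trioxatricyclo[5.4.0.0^{1,3}]undec-4-en-6-yl benzoate
Product: 11 (1R,2S,3R,6S)-2-hydroxy-1-(hydroxymethyl)-7-oxabicyclo[4.1.0]hept-4-en-3-yl benzoate
Conditions: AcOH/H2O 4:1, rt, monitored closely
Reagents that add atoms: none
Why: acid-catalysed acetal hydrolysis cleaves the strained cis-fused 1,3-dioxane acetonide under dilute acetic acid, which the electron-poor, neopentyl-type vinyl oxirane and the benzoate should tolerate, and no stereocentre is involved.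

**Step 7**
Reactants: 11 (1R,2S,3R,6S)-2-hydroxy-1-(hydroxymethyl)-7-oxabicyclo[4.1.0]hept-4-en-3-yl benzoate
Product: 12 [(1R,2S,3R,6S)-3-(benzoyloxy)-2-hydroxy-7-oxabicyclo[4.1.0]hept-4-en-1-yl]methyl benzoate
Conditions: BzCl (1.05 equiv), pyridine, CH2Cl2, −40 to −20 °C
Reagents that add atoms: benzoyl chloride, O=C(Cl)c1ccccc1
Why: chemoselective O-acylation in which the primary C7–OH reacts much faster than the secondary C2–OH shielded by the quaternary C1 and by C3–OBz, so one equivalent of BzCl at low temperature gives the target without touching a stereocentre.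

**Compound list**
1 | 4-chlorobut-2-yn-1-ol | OCC#CCCl | starting material
2 | 4-chlorobut-2-ynal | O=CC#CCCl | intermediate
3 | 2,2-dimethyl-1,3-dioxan-5-one | CC1(C)OCC(=O)CO1 | starting material
4 | (4S)-4-[(1S)-4-chloro-1-hydroxybut-2-yn-1-yl]-2,2-dimethyl-1,3-dioxan-5-one (anti aldol) | ClCC#C[C@H](O)[C@@H]1OC(C)(C)OCC1=O | intermediate
5 | (1R)-4-chloro-1-[(4S)-2,2-dimethyl-5-oxo-1,3-dioxan-4-yl]but-2-yn-1-yl benzoate | ClCC#C[C@@H](OC(=O)c1ccccc1)[C@@H]1OC(C)(C)OCC1=O | intermediate
6 | (1R,2Z)-4-chloro-1-[(4S)-2,2-dimethyl-5-oxo-1,3-dioxan-4-yl]but-2-en-1-yl benzoate | ClC/C=C\[C@@H](OC(=O)c1ccccc1)[C@@H]1OC(C)(C)OCC1=O | intermediate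
7 | 1-{(2Z,4R)-4-(benzoyloxy)-4-[(4S)-2,2-dimethyl-5-oxo-1,3-dioxan-4-yl]but-2-en-1-yl}thiolan-1-ium tetrafluoroborate | C1CC[S+](C1)C/C=C\[C@@H](OC(=O)c1ccccc1)[C@@H]1OC(C)(C)OCC1=O.F[B-](F)(F)F | intermediate
8 | sulfonium ylide of 7 (carbanion on the S-bound allylic carbon, the future C6) | C1CC[S+](C1)[CH-]/C=C\[C@@H](OC(=O)c1ccccc1)[C@@H]1OC(C)(C)OCC1=O | intermediate
9 | ring-closed betaine: cyclohexene formed, C1–O− and C6–thiolanium trans, dioxane cis-fused (CH2O cis to C2–O), C3–OBz trans to C2–O | CC1(C)OC[C@]2([O-])[C@H]([S+]3CCCC3)C=C[C@@H](OC(=O)c3ccccc3)[C@@H]2O1 | intermediate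
10 | (1S,3S,6R,7S)-9,9-dimethyl-2,8,10-trioxatricyclo[5.4.0.0^{1,3}]undec-4-en-6-yl benzoate (the O7,O2-isopropylidene acetal of 11) | CC1(C)OC[C@]23O[C@H]2C=C[C@@H](OC(=O)c2ccccc2)[C@@H]3O1 | intermediate
11 | (1R,2S,3R,6S)-2-hydroxy-1-(hydroxymethyl)-7-oxabicyclo[4.1.0]hept-4-en-3-yl benzoate | OC[C@]12O[C@H]1C=C[C@@H](OC(=O)c1ccccc1)[C@@H]2O | intermediate
12 | [(1R,2S,3R,6S)-3-(benzoyloxy)-2-hydroxy-7-oxabicyclo[4.1.0]hept-4-en-1-yl]methyl benzoate | O=C(OC[C@]12O[C@H]1C=C[C@@H](OC(=O)c1ccccc1)[C@@H]2O)c1ccccc1 | target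

**Totals**
Total step count: 7. Longest linear sequence: 7 steps (1 → 2 → 4 → 5 → 6 → 10 → 11 → 12; compound 3 enters at step 2).

**Three steps most likely to fail**

Step 5 (ylide epoxy-annulation). Equatorial attack would give the C1/C6 epimer, and the desired transition state carries a syn-axial contact between the developing C1 alkoxide and C3–OBz. The ylide can also lose benzoate by vinylogous elimination, and the betaine alkoxide can attack the benzoate. The fallback sets out from 6 and comes back at 10, building the rings one after the other. Heating 6 with PPh3 in MeCN gives the allylic triphenylphosphonium chloride F1. KN(SiMe3)2 at −78 °C then forms only the carbocycle, by intramolecular Wittig olefination of the dioxanone carbonyl, giving the cyclohexa-1,3-diene benzoate F2. Buffered mCPBA at 0 °C epoxidises the more substituted C1=C6 bond from the face opposite the allylic acetal oxygen at C2, giving 10, so the oxirane configuration is set by reagent approach instead of by the carbonyl addition.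

Step 3 (Mitsunobu on a β-hydroxy ketone). Dehydration to the enynone, or SN2′ attack giving an allene, can compete with inversion. The fallback sets out from 2 and comes back at 5 and needs no inversion. A syn-selective aldol of 1,3-bis[(tert-butyldimethylsilyl)oxy]propan-2-one with 2 under O-tert-butyl-D-threonine catalysis (Z-enamine, N-methylpyrrolidone) gives the threo aldol F3 directly. BzCl/pyridine gives the benzoate F4 with retention, HF·pyridine removes both silyl groups to give the keto diol F5, and 2,2-dimethoxypropane/PPTS closes the 1,3-dioxane ring to give 5.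

Step 2 (proline aldol with the chloro-ynal). The propargylic chloride may alkylate proline, the amine may add to the ynal, and the small alkynyl group may lower dr and ee. The fallback sets out from 3 and comes back at 6, carrying the future leaving group as a silyl ether. The same L-proline aldol with 4-[(tert-butyldimethylsilyl)oxy]but-2-ynal gives the anti aldol silyl ether F6. Mitsunobu benzoylation gives the inverted benzoate F7, Lindlar reduction (Pd on CaCO3 poisoned with Pb(OAc)2) gives the Z-alkene F8, HF·pyridine frees the allylic alcohol F9, and PPh3/CCl4 converts it into the allylic chloride 6.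

**Further compounds**
F1 | step 5 | {(2Z,4R)-4-(benzoyloxy)-4-[(4S)-2,2-dimethyl-5-oxo-1,3-dioxan-4-yl]but-2-en-1-yl}triphenylphosphonium chloride | c1ccccc1[P+](c1ccccc1)(c1ccccc1)C/C=C\[C@@H](OC(=O)c1ccccc1)[C@@H]1OC(C)(C)OCC1=O.[Cl-]
F2 | step 5 | (8R,8aR)-2,2-dimethyl-8,8a-dihydro-4H-1,3-benzodioxin-8-yl benzoate | CC1(C)OCC2=CC=C[C@@H](OC(=O)c3ccccc3)[C@@H]2O1
F3 | step 3 | (3S,4R)-1,3-bis[(tert-butyldimethylsilyl)oxy]-7-chloro-4-hydroxyhept-5-yn-2-one | ClCC#C[C@@H](O)[C@@H](C(=O)CO[Si](C)(C)C(C)(C)C)O[Si](C)(C)C(C)(C)C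
F4 | step 3 | (3S,4R)-1,3-bis[(tert-butyldimethylsilyl)oxy]-7-chloro-2-oxohept-5-yn-4-yl benzoate | ClCC#C[C@@H](OC(=O)c1ccccc1)[C@@H](C(=O)CO[Si](C)(C)C(C)(C)C)O[Si](C)(C)C(C)(C)C
F5 | step 3 | (3S,4R)-7-chloro-1,3-dihydroxy-2-oxohept-5-yn-4-yl benzoate | ClCC#C[C@@H](OC(=O)c1ccccc1)[C@@H](C(=O)CO)O
F6 | step 2 | (4S)-4-[(1S)-4-[(tert-butyldimethylsilyl)oxy]-1-hydroxybut-2-yn-1-yl]-2,2-dimethyl-1,3-dioxan-5-one | CC(C)(C)[Si](C)(C)OCC#C[C@H](O)[C@@H]1OC(C)(C)OCC1=O
F7 | step 2 | (1R)-4-[(tert-butyldimethylsilyl)oxy]-1-[(4S)-2,2-dimethyl-5-oxo-1,3-dioxan-4-yl]but-2-yn-1-yl benzoate | CC(C)(C)[Si](C)(C)OCC#C[C@@H](OC(=O)c1ccccc1)[C@@H]1OC(C)(C)OCC1=O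
F8 | step 2 | (1R,2Z)-4-[(tert-butyldimethylsilyl)oxy]-1-[(4S)-2,2-dimethyl-5-oxo-1,3-dioxan-4-yl]but-2-en-1-yl benzoate | CC(C)(C)[Si](C)(C)OC/C=C\[C@@H](OC(=O)c1ccccc1)[C@@H]1OC(C)(C)OCC1=O
F9 | step 2 | (1R,2Z)-4-hydroxy-1-[(4S)-2,2-dimethyl-5-oxo-1,3-dioxan-4-yl]but-2-en-1-yl benzoate | OC/C=C\[C@@H](OC(=O)c1ccccc1)[C@@H]1OC(C)(C)OCC1=O
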